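The runs are calculated on assumed constants.

Amounts first: with 20 mM, 28 mM or 44 mM of starting material against the same partner, the percent curves overlap within the scatter.

| setting | oak | alder | larch | gamma | epsilon | theta | beta |
|---|---|---|---|---|---|---|---|
| starting material | 20 mM | 28 mM | 44 mM | 20 mM | 20 mM | 20 mM | 20 mM (fed, over 9.60 min) |
| partner | 40 mM | 40 mM | 40 mM | 40.0 mM | 40.0 mM | 40.0 mM (fed, over 9.60 min) | 40.0 mM |
| capture agent | 6 mM | 6 mM | 6 mM | 6.00 mM | 6.00 mM | 6.00 mM | 6.00 mM |
| protic impurity | 10 mM | 10 mM | 10 mM | 10.0 mM | 10.0 mM | 10.0 mM | 10.0 mM |
| remark | run made earlier | run made earlier | run made earlier | one stirred flow tank at steady state, fed with the mixture as stated, mean residence time 12 min | everything together in a closed stirred flask, run for 12 min | a stirred flask in which partner is dosed at a steady rate over 9.60 min without added volume, worked up at 12 min | all but starting material at the start; starting material goes in evenly over 9.60 min, the run ends at 12 min |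
| time |  |  |  |  | 12 min | 12 min | 12 min |

| run | time / min | product / % | trapped intermediate / % |
|---|---|---|---|
| oak | 1.50 | 11 | 2 |
| oak | 4.00 | 19 | 2 |
| oak | 8.00 | 24 | 4 |
| oak | 12.0 | 27 | 11 |
| alder | 4.00 | 18 | 0 |
| alder | 8.00 | 26 | 7 |
| alder | 10.0 | 23 | 7 |
| alder | 15.0 | 26 | 11 |
| larch | 2.00 | 10 | 0 |
| larch | 5.00 | 19 | 3 |
| larch | 10.0 | 21 | 9 |
| larch | 15.0 | 27 | 8 |

(each reading ± 2 percentage points)

- the set-up with the highest share of product in all that became product or trapped intermediate, at the outlet or at the end ("none" if the first two lie within 2 percentage points) (gamma / epsilon / theta / beta / none)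
- share of product in all that became product or trapped intermediate, at the outlet or at the end, gamma
- share of product in all that became product or trapped intermediate, at the outlet or at the end, epsilon
- share of product in all that became product or trapped intermediate, at the outlet or at the end, theta
- share of product in all that became product or trapped intermediate, at the outlet or at the end, beta

- the stated concentrations are those of everything mixed, before any reaction; amounts are the same in each set-up
- what was read earlier has a scatter of 2 percentage points, one standard deviation
- the feed brings no volume worth counting
- the earlier runs were made in a closed, stirred flask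
- a reading or a percentage of product counts all its forms, free or not

**What does the fading of product measure?** I read it as the loss of starting material. Oak gains 11 % in 1.50 min and stands at 27 % by 12.0 min. Taking that last reading as the plateau, I divide it by the first rate and get my estimate of the lifetime of starting material, 3.68 min. This is a reading with the scatter in it, and a pseudo-first-order figure for 40 mM of partner at the start.

**And beta?** Count lifetimes. Feeding evenly against that lifetime, and then waiting 0.652 lifetimes after the feed, leaves 18.5 % of the charge as starting material. Product should then reach 22.0 %.

**Trapped intermediate?** In oak it lags. The mean age of fed material at the end is 7.20 min, younger than oak's reading at 8.00 min, where trapped intermediate stood at 4 %. Taking that reading as the estimate, my share for beta is 84.6 %.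

**Epsilon?** It is oak's recipe, so oak's readings at 12.0 min give 71.1 %, less than my share for beta.

**Theta?** No number from me. Theta changes [partner], and the runs held it at 40 mM, 40 mM and 40 mM, so they give no order in it.

The forecast says gamma 63 %, epsilon 73 %, theta 82 %, beta 52 %, best theta, holding that in beta “late material meets the exhausted impurity”. My beta differs from that.

The simulation gives gamma 67.5 %, epsilon 73.7 %, theta 57.9 % and beta 80.4 %, so the best is beta.

    partner + intermediate A ⇌ intermediate C (K = 24.0 M⁻¹, k = 0.0270 M⁻¹ s⁻¹)
    starting material → intermediate A (k = 0.00260 s⁻¹)
    partner + protic impurity → quenched reagent (k = 0.210 M⁻¹ s⁻¹)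
    starting material + partner → product (k = 0.0380 M⁻¹ s⁻¹)
    partner + product ⇌ idle adduct, settled at all times (K = 8.30 M⁻¹)
    capture agent + intermediate C → trapped intermediate (k = 1.50 M⁻¹ s⁻¹)
    partner + intermediate A ⇌ intermediate B (K = 450 M⁻¹, k = 0.0390 M⁻¹ s⁻¹)

At 12.0 min, beta holds 25.5 % starting material against the reckoned 18.5 %, and 21.1 % product against 22.0 %. The theta flask left until 50 min has stood 13.6 of those lifetimes, so the count leaves <0.001 % of its starting material, and the flask holds more than that, 0.00750 %, still hardly any. Between 12.0 min and that time, product in that flask moves from 12.5 % to 14.7 %, while trapped intermediate climbs from 9.11 % to 26.4 %, and the share stands at 35.7 %.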